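The decision is where to spend the next 50 h on this flask, and I would spend it on oak, the added free catalyst.

the same everywhere: substrate 0.81 M; partner 0.405 M; free catalyst 81 mM
- eta: temperature 70 °C; the very flask that is asked about, followed so far
- zeta: temperature 76 °C; run made earlier
- flask: temperature 70 °C; time 2.0 d

| run | time / h | product / % | substrate / % |
|---|---|---|---|
| eta | 10.0 | 37.4 | 62.4 |
| eta | 20.0 | 38.4 | 62.5 |
| eta | 30.0 | 37.3 | 62.1 |
| eta | 40.0 | 38.2 | 62.3 |
| eta | 50.0 | 37.4 | 61.9 |
| zeta | 10.0 | 30.6 | 69.3 |
| zeta | 20.0 | 31.4 | 68.2 |
| zeta | 30.0 | 31.5 | 68.6 |
| zeta | 40.0 | 31.0 | 70.0 |
| zeta | 50.0 | 31.0 | 69.1 |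

(readings scatter by 0.5 percentage points)

- oak: at 2.0 d add free catalyst, 100 % of the amount charged, then wait 50 h
- larch: change nothing and wait 50 h more
- alder: at 2.0 d raise the temperature by 10 K, then wait 50 h
- birch: at 2.0 d take out 90 % of the product then present, then wait 50 h
- ash: at 2.0 d add partner, 50.0 % of the amount charged, then wait 50 h

- product taken out counts as made
- additions bring no volume worth counting

1. product, in percent of the substrate first charged, at 2.0 d
2. the option that brings most further product ("none" if no option brings more than 2 percentage points) (oak / larch / alder / birch / ash / none)
3. product present, with what was taken out counted in, in percent of the substrate first charged, after alder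
4. product present, with what was taken out counted in, in percent of the substrate first charged, after ash

On the board, y is the flat level of product in percent of the substrate charged. The eta run gives y = 37.7 %, and the zeta run gives 31.1 %. Partner is the limiting reagent, yet y stands below what its charge allows, which is 50.0 %. So two people read the same flat line differently.

Ana says the flask has reached equilibrium. Her constant K, product over substrate times partner, reads 6.10 /M at 70 °C and 2.95 /M at 76 °C.

Ben says free catalyst dies while the reaction runs, so each charge of it buys a fixed amount of progress. He calls this the reach W, the integral of d[product]/([substrate][partner]), which closes to ln(substrate fraction left / partner fraction left) divided by the difference of the two charges. The eta run gives W = 2.30 /M, and the hotter zeta run gives 1.48 /M.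

The readings fit both views, but I side with Ben. A constant falling by a factor of 2.07 over so short a step in temperature asks for a great deal of heat, whereas his fall in W asks only that dying gains more from warmth than making does. Larch, alder, birch and ash bring no catalyst, so they buy no reach and each stays at y. Oak's fresh charge buys W again, which gives a substrate-to-partner ratio of 6.45, product 45.8 %, and a gain of 8.1 percentage points.

The forecast, Ana's side, says 37.8 % now, ash as best, 26.1 % after alder and 52.6 % after ash: “The lower plateau when hotter points to an exothermic equilibrium”.

The flask gives 37.6 %, and the best option is oak, which brings 8.6 points against my 8.1 points. Alder leaves 37.6 % and ash leaves 37.6 %.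

    substrate + partner + free catalyst → product + free catalyst, rate k1*[substrate]*[partner]*[free catalyst]/(1 + ([substrate]/sat1)) (0.730 M, k = 1.40 /M²/min, Ea = 35.0 kJ/mol)
    free catalyst → spent catalyst (k = 0.0270 /min, Ea = 102 kJ/mol)
    (constants at 70 °C)

The proof is the run without the path from free catalyst to spent catalyst. In that run product at 2.0 d stands at 50.0 % where the flask holds 37.6 %, a part of the story. With that path in place oak brings 8.6 points, and in the run without it oak brings 0 points. Ana's picture keeps the flask left alone, which holds 37.6 % at 480 h. In the neighbour flask with 1.6 M of partner, same catalyst and temperature, W = 2.30 /M gives 91.3 %, and that flask holds 96.2 %.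

All runs were generated by integration for substances that don't exist.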